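## Structural features

The target is a 6,7-seco-ent-kaurane spirolactone. Ring A (C1–C5, C10; gem-dimethyl at C4, acetoxy at C1, hydroxymethyl C6 on C5) is spiro-joined at C10 to a δ-lactone (C10, C20, O, C7, C8, C9). The lactone is cis-fused along C8–C9 to ring C (C8, C9, C11–C14), and ring D (C8, C14, C13, C16, C15) bridges C8 and C13, so rings C and D form a bicyclo[3.2.1]octane with C14 as the one-carbon bridge. The eight stereocentres are contiguous: C5–C10–C1 on ring A, then C10–C9–C8–C14–C13 and C9–C11, with the quaternary carbons C10 and C8 flanking the tertiary C9. On ring A the C1 acetoxy group, C20 and C6 share one face and C9 takes the other; on ring C the C11 and C14 hydroxyls, H9 and the C15–C16 bridge share the face opposite to C7 and C10. Fragile groups are the exocyclic enone (C17=C16–C15=O), the C14 hydroxyl (β to both the C7 and C15 carbonyls through C8, hence retro-aldol under base), the single acetate among three free hydroxyls, and the lactone, which could migrate to a free C1 hydroxyl. The real difficulty is the absolute control of the vicinal C5/C10 pair, the crowded C10–C9–C8 triad, and the differentiation of the four oxygens carried by C1, C6, C9 and C20 on the way. The key step exploits ring A: C5 carries C6 at the aldehyde level next to quaternary C10, with C1–C2 available as an alkene, which is the product pattern of a Claisen rearrangement of a 2-alkenyl-3,4-dihydro-2H-pyran in which O–C2 is exchanged for C5–C10.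

## Logic of the disconnections

37 from 36: the three O–Si bonds at C6, C11 and C14 are cut last. The free C14 hydroxyl is retro-aldol prone and the free primary C6 hydroxyl would compete in every acylation, so all three are unveiled in one acidic fluoride step. The demand is that enone, acetate and lactone survive, which acidic fluoride allows.

36 from 32: the C16=C17 bond is cut. The exocyclic enone is the most electrophilic group of the target and is added only when the skeleton is complete. C16 is the only enolisable position of 32 because C8 is quaternary; the forward step must enolise the ketone without touching the C1 acetate.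

32 from 31 and 29: the C13–C16 bond of ring D is cut homolytically. This removes the bicyclo[3.2.1]octane and leaves a cyclohexene bearing an acetyl group on C8. The forward step needs a C16 radical (from the bromide 31), 5-exo closure on C13 and not on C12, and attack from the face on which C15 sits, which C8 dictates.

29 from 25 and 28: the C9–C11 and C8–C14 bonds are cut. A cis-1,4-dioxygenated cyclohexene next to an acyl-bearing quaternary carbon is a Diels–Alder retron. The symmetrical diene 28 brings both oxygens at the alcohol level and avoids any regiochemical question. The forward step must choose the lactone face flanked by C1 and must place the acetyl group endo.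

25 from 24, 23, 22, 21 and 20: the C8=C9 bond and the C20 O–C7 ester bond are cut. Both lactone bonds come from an acetoacetate tethered at C20 and a C9 aldehyde, so C7, C8, C15 and C16 arrive as one four-carbon reagent. This demands that the C20 hydroxyl be acylated selectively, that C1 receive its acetate before the C9 oxygen is freed, and that the C9 aldehyde form only when the acetoacetate is in place.

20 from 19 and 18: the C1–O bond is cut back to the C1=C2 alkene. The C20 hydroxyl, homoallylic and on the correct face, directs epoxidation; hydride must then enter at C2, away from quaternary C10.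

18 from 17, 16 and 15: C20 and C6 are returned to ester and aldehyde. Their different oxidation levels are the only handle that tells the two one-carbon arms apart, so the aldehyde is reduced and silylated before the ester is reduced.

15 from 14: the C5–C10 bond is cut and O–C2 reconnected. Ring A with its two adjacent stereocentres becomes a dihydropyran with one carbinol stereocentre and a trisubstituted alkene of defined geometry. A check of the boat geometry confirms that (S)-C2 and the (E)-enoate of 14 translate into the C5/C10 configuration of 37. The forward step demands a purely thermal, acid-free rearrangement.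

14 from 13, 12 and 11: the C10–C20 bond is cut to an alkenylmetal, and C10–Sn/C1–H to the alkyne. syn-Hydrostannation fixes the alkene geometry. Because the enol ether of 11 would not tolerate electrophilic halogen, the ester is introduced by tin–lithium exchange and acylation, not through an alkenyl iodide.

11 from 10, 9, 8 and 7: the enol ether is traced to a δ-lactone and the C2–H bond to a ynone. The only stereocentre that has to be made by a reagent is this carbinol, and an alkynyl ketone is a reliable substrate for asymmetric transfer hydrogenation.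

7 from 3 and 6, 3 from 2 and 1, 6 from 4 and 5: the C1–C2 acyl–alkynyl bond is cut to an acid chloride and a terminal alkyne; the acid chloride comes from the symmetrical anhydride, so no desymmetrisation is needed.

28 from 27 and 26: the two O–Si bonds are cut to the commercial (E,E)-dienyl diacetate, whose geometry must be carried through the enolate.

## Other disconnections considered

Alternative 1: The cut is made at C8–C15 and C14–C16, back to the ring C enone A2 (C13 ketone, C14 silyloxy, C8=C14) and allene A3. Forward, irradiation would give the cis-fused methylenecyclobutane A1; after reduction and activation of C13, a semipinacol shift of C16 from C14 to C13 would expand the four-membered ring into ring D.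
- In its favour: quaternary C8, both ring D carbons and the exocyclic methylene arrive in one step from a C3 gas, and no late methylenation is needed. On this point it is better than the chosen plan.
- Against it: head-to-head regiochemistry and facial selectivity must be secured on a tetrasubstituted, cross-conjugated alkene next to the spiro centre. The shift must move C16 and not C8. C14 must afterwards be reduced with the correct configuration and C15 oxidised to the ketone.
- Comparison: the ring D stage would take about five or six operations against three in the chosen plan. A2 presupposes ring C on the spirolactone, and the alternative says nothing about C5/C10, so it would still need the ring A solution used here; on ring A the two plans are equal.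

Alternative 2: The cut is made at C1–C10. A Lewis acid would activate the aldehyde of A5, and the γ-carbon C10 of its silyl dienol ether would attack C1 to give the spiro unsaturated lactone A4.
- In its favour: ring A, quaternary C10 and the C1 carbinol form in one step. The C1 hydroxyl is delivered directly, where the chosen plan spends two steps (epoxidation, hydride opening); on this point the alternative is better. The unsaturated lactone is obtained at once, which is equal to the chosen plan.
- Against it: C10 and C1 would both be controlled by the single C5 centre through an open or closed transition state. C5 itself would have to be made enantioselectively by separate chemistry. γ-Attack at a fully substituted carbon next to C4 competes with α-attack at C8. A4 lacks the C8 acyl group, so the later ring C annulation would use a weaker dienophile or need an extra acylation.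
- Comparison: the chosen [3,3] shift derives both C5 and C10 from one easily made carbinol centre, with the relative configuration fixed by alkene geometry and an enforced boat. This is mechanistically more secure, at the cost of more steps around ring A.

Alternative 3: The cut is made at C13–C16, as in the chosen plan, but in a polar sense. A nucleophilic phosphine would add to C17 of the acryloyl group of A7, the enolate carbon C16 would add to C13 of the ring C enone, and loss of the catalyst would give the tetracyclic 11-ketone A6 with the exocyclic methylene in place.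
- In its favour: ring D and C16=C17 form in one catalytic step, without bromination, silane or a separate methylenation. For this stage it is better in step count (one against three). It closes the same bond from the same face, which is equal.
- Against it: A7 needs an acryloyl group on quaternary C8 (a very reactive vinyl ketone) and a C11 ketone with the C14 silyloxy group in the γ-position, where it can be eliminated under nucleophilic catalysis. The C11 and C14 oxygens would have to be differentiated, which the symmetrical diene of the chosen plan avoids. The 11-ketone of A6 must finally be reduced in the presence of the exocyclic enone.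
- Comparison: the chosen plan brings C11 and C14 in at the alcohol level with the final configuration and pays with a longer, radical ring D sequence.

Key step: step 9

Assumption: atom numbers follow the kaurane skeleton of the target, and the (S,S) ruthenium catalyst is taken to give the (S) propargylic alcohol as with other alkynyl ketones; the antipodal catalyst would be used if the assay showed otherwise.

## Steps

Step 1
Reactants: 1 3,3-dimethylglutaric anhydride
Product: 2 5-methoxy-3,3-dimethyl-5-oxopentanoic acid
Conditions: MeOH, reflux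
Reagents that add atoms: methanol (CO)
Why: Alcoholysis of the symmetrical cyclic anhydride should give the half ester without any selectivity issue; no stereocentre is formed.

Step 2
Reactants: 2 5-methoxy-3,3-dimethyl-5-oxopentanoic acid
Product: 3 methyl 5-chloro-3,3-dimethyl-5-oxopentanoate
Conditions: (COCl)2, DMF (cat.), DCM, 0 °C to rt
Reagents that add atoms: oxalyl chloride (ClC(=O)C(Cl)=O)
Why: Standard acid chloride formation through the chloroiminium catalyst; the methyl ester is inert.

Step 3
Reactants: 4 prop-2-yn-1-ol; 5 4-methoxybenzyl chloride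
Product: 6 1-methoxy-4-[(prop-2-yn-1-yloxy)methyl]benzene
Conditions: NaH, n-Bu4NI (cat.), THF, 0 °C to rt
Reagents that add atoms: none
Why: Williamson ether synthesis of a primary alkoxide with a benzylic chloride.

Step 4
Reactants: 3 methyl 5-chloro-3,3-dimethyl-5-oxopentanoate; 6 1-methoxy-4-[(prop-2-yn-1-yloxy)methyl]benzene
Product: 7 methyl 8-[(4-methoxyphenyl)methoxy]-3,3-dimethyl-5-oxooct-6-ynoate
Conditions: PdCl2(PPh3)2 (2 mol %), CuI (4 mol %), Et3N, THF, rt
Reagents that add atoms: none
Why: Acyl Sonogashira coupling: oxidative addition of the acid chloride to zerovalent palladium, transmetalation from the copper acetylide and reductive elimination give the ynone; the ester is untouched.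

Step 5
Reactants: 7 methyl 8-[(4-methoxyphenyl)methoxy]-3,3-dimethyl-5-oxooct-6-ynoate
Product: 9 (6S)-6-{3-[(4-methoxyphenyl)methoxy]prop-1-yn-1-yl}-4,4-dimethyloxan-2-one, via hydroxy ester 8 (not isolated)
Conditions: Ru[(S,S)-TsDPEN](p-cymene) (1 mol %), i-PrOH, rt; then PPTS (cat.), PhMe, 80 °C
Reagents that add atoms: none
Why: Noyori asymmetric transfer hydrogenation of the alkynyl ketone: the alkyne takes the place of the π-substituent in the six-membered hydride-transfer transition state, so the (S,S) catalyst should give the (S) carbinol that becomes C2; the base-free amido complex spares the ynone. Acid-catalysed lactonisation is helped by the gem-dimethyl group (Thorpe–Ingold effect).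

Step 6
Reactants: 9 (6S)-6-{3-[(4-methoxyphenyl)methoxy]prop-1-yn-1-yl}-4,4-dimethyloxan-2-one
Product: 11 (2S)-2-{3-[(4-methoxyphenyl)methoxy]prop-1-yn-1-yl}-4,4-dimethyl-3,4-dihydro-2H-pyran, via lactol 10 (not isolated)
Conditions: i-Bu2AlH, DCM, −78 °C; then MsCl, Et3N, DCM, 0 to 40 °C
Reagents that add atoms: none
Why: Half-reduction of the δ-lactone to the lactol, then mesylation and loss of methanesulfonate towards C5 (the only β-hydrogens) gives the cyclic enol ether; the carbinol centre is not touched.

Step 7
Reactants: 11 (2S)-2-{3-[(4-methoxyphenyl)methoxy]prop-1-yn-1-yl}-4,4-dimethyl-3,4-dihydro-2H-pyran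
Product: 12 tributyl{(1E)-1-[(2S)-4,4-dimethyl-3,4-dihydro-2H-pyran-2-yl]-3-[(4-methoxyphenyl)methoxy]prop-1-en-2-yl}stannane
Conditions: Bu3SnH, PdCl2(PPh3)2 (2 mol %), THF, 0 °C to rt
Reagents that add atoms: tributyltin hydride (CCCC[SnH](CCCC)CCCC)
Why: Palladium-catalysed hydrostannation adds H and Sn to the same face of the alkyne; tin should go to C10, the alkyne carbon remote from the branched ring carbon, so that C2 and the PMB-oxymethyl group C9 end up cis.

Step 8
Reactants: 12 tributyl{(1E)-1-[(2S)-4,4-dimethyl-3,4-dihydro-2H-pyran-2-yl]-3-[(4-methoxyphenyl)methoxy]prop-1-en-2-yl}stannane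
Product: 14 methyl (2E)-3-[(2S)-4,4-dimethyl-3,4-dihydro-2H-pyran-2-yl]-2-{[(4-methoxyphenyl)methoxy]methyl}prop-2-enoate, via alkenyllithium 13 (not isolated)
Conditions: n-BuLi, THF, −78 °C; then ClCO2Me (excess, inverse addition), −78 to −40 °C
Reagents that add atoms: methyl chloroformate (COC(=O)Cl); n-butyllithium (CCCC[Li], lithium of 13 only)
Why: Tin–lithium exchange and acylation of the alkenyllithium both proceed with retention, so the ester C20 ends trans to C2. This route avoids electrophilic iodine, which the enol ether would not survive.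

Step 9
Reactants: 14 methyl (2E)-3-[(2S)-4,4-dimethyl-3,4-dihydro-2H-pyran-2-yl]-2-{[(4-methoxyphenyl)methoxy]methyl}prop-2-enoate
Product: 15 methyl (1S,6R)-6-formyl-1-{[(4-methoxyphenyl)methoxy]methyl}-5,5-dimethylcyclohex-2-ene-1-carboxylate
Conditions: o-xylene (0.02 M, degassed), N,O-bis(trimethylsilyl)acetamide (0.1 equiv), 210 °C, sealed silylated tube
Reagents that add atoms: none
Why: A concerted, suprafacial [3,3]-sigmatropic (Claisen) shift of the allyl vinyl ether C5=C6–O–C2–C1=C10 forms C5–C10 as O–C2 breaks, and C6 becomes the aldehyde. The closest known reaction type is the thermal rearrangement of 2-alkenyl-3,4-dihydro-2H-pyrans to cyclohex-3-ene carbaldehydes. Ring A (C5–C10–C1–C2–C3–C4) closes as a ring contraction in which C3–C4 of the pyran stay in place, so the six reacting atoms can only adopt a boat, bicyclo[2.2.2]-like array. C5 and C10 are set by chirality transfer from the (S) carbinol centre C2, which is consumed: the alkenyl group must sit in the flagpole position on the face defined by C2, so C10 reaches only one face of the enol ether. The relative configuration follows from the alkene geometry: in the boat the substituent cis to C2 (C9) points to the C3–C4 bridge and the ester C20 to the O–C6 bridge, which places C20 cis to C6. The step needs geometric integrity of the (E)-enoate and a neutral medium, because the enol ether and the epimerisable C5 aldehyde are acid-sensitive. The acceptor at the bond-forming terminus and the new quaternary centre raise the barrier, hence the high temperature, high dilution and acid scavenger.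

Step 10
Reactants: 15 methyl (1S,6R)-6-formyl-1-{[(4-methoxyphenyl)methoxy]methyl}-5,5-dimethylcyclohex-2-ene-1-carboxylate
Product: 17 methyl (1S,6R)-6-{[(tert-butyldimethylsilyl)oxy]methyl}-1-{[(4-methoxyphenyl)methoxy]methyl}-5,5-dimethylcyclohex-2-ene-1-carboxylate, via hydroxy ester 16 (not isolated)
Conditions: NaBH4, MeOH/THF, −40 °C, AcOH quench; then TBSCl, imidazole, DMF, 0 °C to rt
Reagents that add atoms: tert-butyldimethylsilyl chloride (CC(C)(C)[Si](C)(C)Cl)
Why: Borohydride reduces the aldehyde and not the hindered ester; immediate silylation pre-empts lactonisation onto the cis ester and marks C6 as the arm that stays protected to the end.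

Step 11
Reactants: 17 methyl (1S,6R)-6-{[(tert-butyldimethylsilyl)oxy]methyl}-1-{[(4-methoxyphenyl)methoxy]methyl}-5,5-dimethylcyclohex-2-ene-1-carboxylate
Product: 18 {6-[(tert-butyldimethylsilyloxy)methyl]-1-[(4-methoxybenzyloxy)methyl]-5,5-dimethylcyclohex-2-en-1-yl}methanol (C20 hydroxymethyl cis to the C6 arm)
Conditions: LiAlH4, Et2O, 0 °C
Reagents that add atoms: none
Why: Hydride reduction of the neopentyl ester gives the C20 alcohol; silyl and PMB ethers and the alkene are inert.

Step 12
Reactants: 18 {6-[(tert-butyldimethylsilyloxy)methyl]-1-[(4-methoxybenzyloxy)methyl]-5,5-dimethylcyclohex-2-en-1-yl}methanol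
Product: 19 C1–C2 epoxide of 18 (epoxide oxygen on the face of C20 and C6)
Conditions: VO(acac)2 (5 mol %), t-BuOOH, DCM, 0 °C to rt
Reagents that add atoms: tert-butyl hydroperoxide (CC(C)(C)OO)
Why: Hydroxyl-directed epoxidation: the vanadium alkoxide of the homoallylic C20 hydroxyl delivers oxygen to the alkene face on which C20 stands, which fixes the C1–O configuration.

Step 13
Reactants: 19 C1–C2 epoxide of 18
Product: 20 2-(hydroxymethyl)-3-[(tert-butyldimethylsilyloxy)methyl]-2-[(4-methoxybenzyloxy)methyl]-4,4-dimethylcyclohexan-1-ol (C1 hydroxyl, C20 and C6 all cis)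
Conditions: LiAlH4, THF, 0 to 65 °C
Reagents that add atoms: none
Why: SN2 opening of the epoxide by hydride should occur at C2, because C1 is neopentyl (next to quaternary C10); the C1–O bond and its configuration are retained. The alkoxyaluminate at C20 sits on the epoxide face and cannot deliver hydride internally.

Step 14
Reactants: 20 diol (C1 and C20 hydroxyls)
Product: 21 C20 acetoacetate of 20 (C1 hydroxyl free)
Conditions: diketene (1.05 equiv), DMAP (5 mol %), THF, −30 to 0 °C
Reagents that add atoms: diketene (C=C1CC(=O)O1)
Why: Nucleophile-catalysed acetoacetylation is sterically demanding and should select the primary C20 hydroxyl over the secondary C1 hydroxyl next to the quaternary carbon.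

Step 15
Reactants: 21 C20 acetoacetate
Product: 22 C1 acetate, C20 acetoacetate
Conditions: Ac2O, pyridine, rt to 40 °C
Reagents that add atoms: acetic anhydride (CC(=O)OC(C)=O)
Why: Acetylation of the remaining equatorial secondary hydroxyl; without a stronger base or acyl-transfer catalyst the β-keto ester should not be O-acetylated. The acetate also blocks the C1 oxygen from trapping the benzylic cation in step 16 and from attacking the lactone later.

Step 16
Reactants: 22 C1 acetate, C20 acetoacetate
Product: 23 C9 alcohol
Conditions: DDQ, DCM/pH 7 buffer, 0 °C to rt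
Reagents that add atoms: none
Why: Oxidative cleavage of the 4-methoxybenzyl ether through the benzylic oxocarbenium ion and its hydrolysis; silyl ether, acetate and acetoacetate are unaffected.

Step 17
Reactants: 23 C9 alcohol
Product: 25 4-acetyl-11-[(tert-butyldimethylsilyloxy)methyl]-10,10-dimethyl-3-oxo-2-oxaspiro[5.5]undec-4-en-7-yl acetate, via aldehyde 24 (not isolated)
Conditions: Dess–Martin periodinane, DCM, 0 °C to rt; then piperidine (10 mol %), AcOH (10 mol %), 4 Å MS, DCM, rt
Reagents that add atoms: none
Why: Oxidation gives a non-enolisable neopentyl aldehyde, and intramolecular Knoevenagel condensation with the tethered acetoacetate closes the six-membered lactone. The ring enforces the geometry (C7 cis to C10), and C10 has no hydrogen that would allow deconjugation.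

Step 18
Reactants: 26 (1E,3E)-buta-1,3-diene-1,4-diyl diacetate
Product: 28 (1E,3E)-1,4-bis(tert-butyldimethylsilyloxy)buta-1,3-diene, via dilithium dienediolate 27 (not isolated)
Conditions: MeLi (4.2 equiv), DME, −20 to 0 °C; then TBSCl (2.3 equiv), DMPU, 0 °C to rt
Reagents that add atoms: tert-butyldimethylsilyl chloride (CC(C)(C)[Si](C)(C)Cl); methyllithium ([Li]C, lithium of 27 only)
Why: Cleavage of enol acetates by methyllithium gives lithium enolates with retention of alkene geometry, and O-silylation keeps it, so the (E,E) diene is expected.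

Step 19
Reactants: 25 spiro 3-acetyl unsaturated lactone; 28 (1E,3E)-1,4-bis(tert-butyldimethylsilyloxy)buta-1,3-diene
Product: 29 Diels–Alder adduct (ring C cyclohexene cis-fused to the lactone; C8 acetyl; C11 and C14 silyloxy cis to the acetyl group and H9)
Conditions: PhMe (1 M), BHT (cat.), 80 to 110 °C, sealed tube
Reagents that add atoms: none
Why: Normal-demand Diels–Alder reaction of the doubly activated C8=C9 alkene with a symmetrical electron-rich diene, so there is no regiochemical issue. The diene body should lie over the acetyl/H9 side and away from the spiro ring (acetyl endo), which puts both silyloxy groups cis to the acetyl group and H9. Attack is expected on the lactone face flanked by the small C1 acetoxy group and not on the face flanked by the C5 silyloxymethyl arm and the axial C4 methyl group, which sets C8, C9, C11 and C14 relative to C10.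

Step 20
Reactants: 29 Diels–Alder adduct
Product: 31 C16 bromide (bromoacetyl group on C8), via trimethylsilyl enol ether 30 (not isolated)
Conditions: TMSOTf, Et3N, DCM, 0 °C; then NBS, THF, −78 °C
Reagents that add atoms: N-bromosuccinimide (O=C1CCC(=O)N1Br); trimethylsilyl trifluoromethanesulfonate (C[Si](C)(C)OS(=O)(=O)C(F)(F)F, silyl group of 30 only)
Why: Soft enolisation silylates the methyl ketone (its only enolisable side, C8 being quaternary) much faster than the acetate, and the silyl enol ether reacts with the bromonium source far faster than the ring alkene does.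

Step 21
Reactants: 31 C16 bromide
Product: 32 tetracyclic 15-ketone (ring D closed; C6, C11, C14 silyl ethers; C1 acetate)
Conditions: (Me3Si)3SiH (slow addition), AIBN (cat.), PhMe (0.005 M), 90 °C
Reagents that add atoms: none
Why: Bromine abstraction gives the α-keto radical, which should close 5-exo-trig on C13. The tether C15–C8–C14 reaches only the face on which C15 stands, which sets C13, and the C12 radical is then reduced. The slow hydrogen donor at high dilution leaves time for ring closure, and the bridged geometry disfavours the 6-endo mode.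

Step 22
Reactants: 32 tetracyclic 15-ketone
Product: 36 16-methylene-15-ketone (tris-silyl ether of the target), via trimethylsilyl enol ether 33 (not isolated), via Mannich base 34 (not isolated), via ammonium iodide 35 (not isolated)
Conditions: TMSOTf, Et3N, DCM, 0 °C; then Me2N=CH2 I, DCM, rt; then MeI, THF, rt; NaHCO3 (aq)
Reagents that add atoms: N,N-dimethylmethyleneiminium iodide (C=[N+](C)C.[I-]); trimethylsilyl trifluoromethanesulfonate (C[Si](C)(C)OS(=O)(=O)C(F)(F)F, silyl group of 33 only); iodomethane (CI, N-methyl of 35 only)
Why: Mannich methylenation through the silyl enol ether (Eschenmoser's salt), then quaternisation and β-elimination. C16 is the only enolisable position and C13 is a bridgehead, so only the exocyclic alkene can form; soft enolisation spares the acetate.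

Step 23
Reactants: 36 16-methylene-15-ketone (tris-silyl ether)
Product: 37 CNP0225182.1 (target)
Conditions: HF·pyridine, THF/pyridine, 0 °C to rt
Reagents that add atoms: none
Why: Global desilylation under acidic fluoride conditions frees the C6, C11 and C14 hydroxyls without the base that would trigger retro-aldol cleavage at C14, conjugate addition to the enone or acetate migration.

## Compound list

1 | 3,3-dimethylglutaric anhydride | CC1(C)CC(=O)OC(=O)C1 | starting material
2 | 5-methoxy-3,3-dimethyl-5-oxopentanoic acid | COC(=O)CC(C)(C)CC(=O)O | intermediate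
3 | methyl 5-chloro-3,3-dimethyl-5-oxopentanoate | COC(=O)CC(C)(C)CC(=O)Cl | intermediate
4 | prop-2-yn-1-ol | C#CCO | starting material
5 | 4-methoxybenzyl chloride | COc1ccc(CCl)cc1 | starting material
6 | 1-methoxy-4-[(prop-2-yn-1-yloxy)methyl]benzene | C#CCOCc1ccc(OC)cc1 | intermediate
7 | methyl 8-[(4-methoxyphenyl)methoxy]-3,3-dimethyl-5-oxooct-6-ynoate | COC(=O)CC(C)(C)CC(=O)C#CCOCc1ccc(OC)cc1 | intermediate
8 | methyl (5S)-5-hydroxy-8-[(4-methoxyphenyl)methoxy]-3,3-dimethyloct-6-ynoate | COC(=O)CC(C)(C)C[C@H](O)C#CCOCc1ccc(OC)cc1 | intermediate (not isolated)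
9 | (6S)-6-{3-[(4-methoxyphenyl)methoxy]prop-1-yn-1-yl}-4,4-dimethyloxan-2-one | O=C1CC(C)(C)C[C@@H](C#CCOCc2ccc(OC)cc2)O1 | intermediate
10 | (6S)-6-{3-[(4-methoxyphenyl)methoxy]prop-1-yn-1-yl}-4,4-dimethyloxan-2-ol (anomer mixture) | OC1CC(C)(C)C[C@@H](C#CCOCc2ccc(OC)cc2)O1 | intermediate (not isolated)
11 | (2S)-2-{3-[(4-methoxyphenyl)methoxy]prop-1-yn-1-yl}-4,4-dimethyl-3,4-dihydro-2H-pyran | COc1ccc(COCC#C[C@@H]2CC(C)(C)C=CO2)cc1 | intermediate
12 | tributyl{(1E)-1-[(2S)-4,4-dimethyl-3,4-dihydro-2H-pyran-2-yl]-3-[(4-methoxyphenyl)methoxy]prop-1-en-2-yl}stannane | CCCC[Sn](CCCC)(CCCC)/C(COCc1ccc(OC)cc1)=C/[C@@H]1CC(C)(C)C=CO1 | intermediate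
13 | alkenyllithium from 12 (lithium in place of tin, same geometry) | [Li]/C(COCc1ccc(OC)cc1)=C/[C@@H]1CC(C)(C)C=CO1 | intermediate (not isolated)
14 | methyl (2E)-3-[(2S)-4,4-dimethyl-3,4-dihydro-2H-pyran-2-yl]-2-{[(4-methoxyphenyl)methoxy]methyl}prop-2-enoate | COC(=O)/C(COCc1ccc(OC)cc1)=C/[C@@H]1CC(C)(C)C=CO1 | intermediate (key-step precursor)
15 | methyl (1S,6R)-6-formyl-1-{[(4-methoxyphenyl)methoxy]methyl}-5,5-dimethylcyclohex-2-ene-1-carboxylate | COC(=O)[C@@]1(COCc2ccc(OC)cc2)C=CCC(C)(C)[C@H]1C=O | intermediate (key-step product)
16 | methyl (1S,6R)-6-(hydroxymethyl)-1-{[(4-methoxyphenyl)methoxy]methyl}-5,5-dimethylcyclohex-2-ene-1-carboxylate | COC(=O)[C@@]1(COCc2ccc(OC)cc2)C=CCC(C)(C)[C@H]1CO | intermediate (not isolated)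
17 | methyl (1S,6R)-6-{[(tert-butyldimethylsilyl)oxy]methyl}-1-{[(4-methoxyphenyl)methoxy]methyl}-5,5-dimethylcyclohex-2-ene-1-carboxylate | COC(=O)[C@@]1(COCc2ccc(OC)cc2)C=CCC(C)(C)[C@H]1CO[Si](C)(C)C(C)(C)C | intermediate
18 | {6-[(tert-butyldimethylsilyloxy)methyl]-1-[(4-methoxybenzyloxy)methyl]-5,5-dimethylcyclohex-2-en-1-yl}methanol (C20 hydroxymethyl cis to C6 arm) | OC[C@@]1(COCc2ccc(OC)cc2)C=CCC(C)(C)[C@H]1CO[Si](C)(C)C(C)(C)C | intermediate
19 | C1–C2 epoxide of 18 (oxygen cis to C20 and C6) | OC[C@@]1(COCc2ccc(OC)cc2)[C@H]3O[C@H]3CC(C)(C)[C@H]1CO[Si](C)(C)C(C)(C)C | intermediate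
20 | 2-(hydroxymethyl)-3-[(tert-butyldimethylsilyloxy)methyl]-2-[(4-methoxybenzyloxy)methyl]-4,4-dimethylcyclohexan-1-ol (C1 OH, C20, C6 all cis) | OC[C@@]1(COCc2ccc(OC)cc2)[C@@H](O)CCC(C)(C)[C@H]1CO[Si](C)(C)C(C)(C)C | intermediate
21 | C20 3-oxobutanoate (acetoacetate) of 20 | CC(=O)CC(=O)OC[C@@]1(COCc2ccc(OC)cc2)[C@@H](O)CCC(C)(C)[C@H]1CO[Si](C)(C)C(C)(C)C | intermediate
22 | C1 acetate of 21 | CC(=O)CC(=O)OC[C@@]1(COCc2ccc(OC)cc2)[C@@H](OC(C)=O)CCC(C)(C)[C@H]1CO[Si](C)(C)C(C)(C)C | intermediate
23 | C9 alcohol (PMB removed from 22) | CC(=O)CC(=O)OC[C@@]1(CO)[C@@H](OC(C)=O)CCC(C)(C)[C@H]1CO[Si](C)(C)C(C)(C)C | intermediate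
24 | C9 aldehyde | CC(=O)CC(=O)OC[C@@]1(C=O)[C@@H](OC(C)=O)CCC(C)(C)[C@H]1CO[Si](C)(C)C(C)(C)C | intermediate (not isolated)
25 | 4-acetyl-11-[(tert-butyldimethylsilyloxy)methyl]-10,10-dimethyl-3-oxo-2-oxaspiro[5.5]undec-4-en-7-yl acetate | CC(=O)C1=C[C@]2(COC1=O)[C@@H](OC(C)=O)CCC(C)(C)[C@H]2CO[Si](C)(C)C(C)(C)C | intermediate
26 | (1E,3E)-buta-1,3-diene-1,4-diyl diacetate | CC(=O)O/C=C/C=C/OC(C)=O | starting material
27 | dilithium (1E,3E)-buta-1,3-diene-1,4-diolate | [Li]O/C=C/C=C/O[Li] | intermediate (not isolated)
28 | (1E,3E)-1,4-bis(tert-butyldimethylsilyloxy)buta-1,3-diene | CC(C)(C)[Si](C)(C)O/C=C/C=C/O[Si](C)(C)C(C)(C)C | intermediate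
29 | Diels–Alder adduct: ring C cyclohexene (C12=C13) cis-fused to the spiro lactone, acetyl on C8, C11 and C14 tert-butyldimethylsilyloxy cis to acetyl and H9 | CC(=O)[C@@]23C(=O)OC[C@]4([C@@H](OC(C)=O)CCC(C)(C)[C@H]4CO[Si](C)(C)C(C)(C)C)[C@@H]2[C@@H](O[Si](C)(C)C(C)(C)C)C=C[C@H]3O[Si](C)(C)C(C)(C)C | intermediate
30 | trimethylsilyl enol ether of 29 (C15–O–Si, C15=C16) | C=C(O[Si](C)(C)C)[C@@]23C(=O)OC[C@]4([C@@H](OC(C)=O)CCC(C)(C)[C@H]4CO[Si](C)(C)C(C)(C)C)[C@@H]2[C@@H](O[Si](C)(C)C(C)(C)C)C=C[C@H]3O[Si](C)(C)C(C)(C)C | intermediate (not isolated)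
31 | C16 bromide (bromoacetyl on C8) | BrCC(=O)[C@@]23C(=O)OC[C@]4([C@@H](OC(C)=O)CCC(C)(C)[C@H]4CO[Si](C)(C)C(C)(C)C)[C@@H]2[C@@H](O[Si](C)(C)C(C)(C)C)C=C[C@H]3O[Si](C)(C)C(C)(C)C | intermediate
32 | tetracyclic 15-ketone (bicyclo[3.2.1]octane closed, C16 methylene unsubstituted) | C1C(=O)[C@@]23C(=O)OC[C@]4([C@@H](OC(C)=O)CCC(C)(C)[C@H]4CO[Si](C)(C)C(C)(C)C)[C@@H]2[C@@H](O[Si](C)(C)C(C)(C)C)C[C@@H]1[C@H]3O[Si](C)(C)C(C)(C)C | intermediate
33 | trimethylsilyl enol ether of 32 (C15=C16) | C1=C(O[Si](C)(C)C)[C@@]23C(=O)OC[C@]4([C@@H](OC(C)=O)CCC(C)(C)[C@H]4CO[Si](C)(C)C(C)(C)C)[C@@H]2[C@@H](O[Si](C)(C)C(C)(C)C)C[C@@H]1[C@H]3O[Si](C)(C)C(C)(C)C | intermediate (not isolated)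
34 | Mannich base (C16 dimethylaminomethyl, C16 epimers) | CN(C)CC1C(=O)[C@@]23C(=O)OC[C@]4([C@@H](OC(C)=O)CCC(C)(C)[C@H]4CO[Si](C)(C)C(C)(C)C)[C@@H]2[C@@H](O[Si](C)(C)C(C)(C)C)C[C@@H]1[C@H]3O[Si](C)(C)C(C)(C)C | intermediate (not isolated)
35 | trimethylammonium iodide of 34 | C[N+](C)(C)CC1C(=O)[C@@]23C(=O)OC[C@]4([C@@H](OC(C)=O)CCC(C)(C)[C@H]4CO[Si](C)(C)C(C)(C)C)[C@@H]2[C@@H](O[Si](C)(C)C(C)(C)C)C[C@@H]1[C@H]3O[Si](C)(C)C(C)(C)C.[I-] | intermediate (not isolated)
36 | 16-methylene-15-ketone, C6, C11, C14 tris(tert-butyldimethylsilyl) ether of the target | C=C1C(=O)[C@@]23C(=O)OC[C@]4([C@@H](OC(C)=O)CCC(C)(C)[C@H]4CO[Si](C)(C)C(C)(C)C)[C@@H]2[C@@H](O[Si](C)(C)C(C)(C)C)C[C@@H]1[C@H]3O[Si](C)(C)C(C)(C)C | intermediate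
37 | CNP0225182.1 | C=C1C(=O)[C@@]23C(=O)OC[C@]4([C@@H](OC(C)=O)CCC(C)(C)[C@H]4CO)[C@@H]2[C@@H](O)C[C@@H]1[C@H]3O | target

## Step count and least certain steps

Total step count: 23. Longest linear sequence: 21 steps (steps 1, 2, 4–17 and 19–23; steps 3 and 18 are side branches).

**Step 9 (key step).** The rearrangement may be too slow to compete with thermal degradation of the enol ether or with epimerisation of the C5 aldehyde. The ester at the bond-forming terminus retards the shift, a quaternary centre is formed, and in the boat the C9 arm is pressed against the C4 methyl groups. The fallback changes the rearranging species from an enol ether to an ester enolate; it sets out from 9 and comes back at 16.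
- Hydrostannation of 9 as in step 7 would give the stannyl lactone F1.
- Iodine would exchange tin for iodine with retention to give the alkenyl iodide F2; no enol ether is present at this stage.
- Palladium-catalysed methoxycarbonylation (PdCl2(PPh3)2, CO, MeOH, Et3N) would give the enoate lactone F3.
- LiN(SiMe3)2 with Me3SiCl at −78 °C would convert the lactone into its ketene silyl acetal F4.
- On warming (PhMe, 80–110 °C), F4 should undergo the same boat-constrained [3,3] shift as an Ireland–Claisen ring contraction at far lower temperature. Hydrolysis of the silyl ester would give the acid F5, with C5 and C10 as in 15 and C6 as a carboxylic acid.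
- BH3·THF would reduce the acid in the presence of the methyl ester to give 16, which is silylated as in step 10.

**Step 19.** The cycloaddition may stall or lose facial discrimination, because the silyloxy-bearing diene terminus has to bond to C9 next to the spiro quaternary carbon. On prolonged heating the dienophile can instead react through its acetyl group as an oxadiene or take up the diene by simple conjugate addition. The fallback replaces the thermal, substrate-controlled concerted process by a chelate-organised two-bond annulation with a smaller diene; it sets out from 25 (diene from 26) and comes back at 29.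
- 26 would be converted as in step 18, but with Me3SiCl, into (1E,3E)-1,4-bis(trimethylsilyloxy)buta-1,3-diene F6.
- Under two-point Lewis acid activation of the 1,3-dicarbonyl unit (Eu(fod)3 or ZnCl2, DCM, −40 °C), F6 should add to 25 by vinylogous Mukaiyama–Michael addition at C9 and aldol-type closure at C8, giving the bis(trimethylsilyl) adduct F7.
- Citric acid in MeOH would free the 11,14-diol F8.
- TBSOTf with 2,6-lutidine would return 29.

**Step 21.** The α-keto radical may be reduced before it cyclises, or may close on C12 (6-endo) to a bicyclo[2.2.2]octane. The carbonyl group lies inside the forming ring, which twists the radical out of conjugation in the 5-exo transition state and slows ring closure. The fallback removes the carbonyl from the radical tether; it sets out from 31 and comes back at 32.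
- NaBH4 (MeOH/THF, −40 °C, acidic quench) would reduce the ketone to the bromohydrin F9 (C15 epimers).
- With (Me3Si)3SiH and AIBN, the simple primary alkyl radical of F9 should close 5-exo on C13 without the stereoelectronic handicap, giving the ring D alcohol F10.
- Dess–Martin oxidation of F10 would give 32.

**Step 13.** Hydride may open the epoxide slowly or at the wrong carbon. The anti trajectory at C2 in the trans-diaxial mode runs between the axial C9 arm and an axial C4 methyl group, while the conformationally preferred diaxial opening would be at neopentyl C1. The fallback delivers the C1 oxygen intramolecularly from C20; it sets out from 18 and comes back at 20.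
- Boc2O with DMAP would give the tert-butyl carbonate F11.
- Iodine (MeCN, NaHCO3, −20 °C) would activate the alkene from the face opposite C20. The carbonate carbonyl can only reach C1 in a six-membered ring, giving the iodo cyclic carbonate F12 with the C1–O bond cis to C20.
- Bu3SnH with AIBN would remove iodine to give the cyclic carbonate F13.
- K2CO3 in MeOH would release the diol 20.

## Further compounds

F1 | step 9 | (6S)-6-[(1E)-3-[(4-methoxyphenyl)methoxy]-2-(tributylstannyl)prop-1-en-1-yl]-4,4-dimethyloxan-2-one | CCCC[Sn](CCCC)(CCCC)/C(COCc1ccc(OC)cc1)=C/[C@@H]1CC(C)(C)CC(=O)O1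
F2 | step 9 | (6S)-6-[(1E)-2-iodo-3-[(4-methoxyphenyl)methoxy]prop-1-en-1-yl]-4,4-dimethyloxan-2-one | I/C(COCc1ccc(OC)cc1)=C/[C@@H]1CC(C)(C)CC(=O)O1
F3 | step 9 | methyl (2E)-3-[(2S)-4,4-dimethyl-6-oxooxan-2-yl]-2-{[(4-methoxyphenyl)methoxy]methyl}prop-2-enoate | COC(=O)/C(COCc1ccc(OC)cc1)=C/[C@@H]1CC(C)(C)CC(=O)O1
F4 | step 9 | methyl (2E)-3-[(2S)-4,4-dimethyl-6-(trimethylsilyloxy)-3,4-dihydro-2H-pyran-2-yl]-2-{[(4-methoxyphenyl)methoxy]methyl}prop-2-enoate | COC(=O)/C(COCc1ccc(OC)cc1)=C/[C@@H]1CC(C)(C)C=C(O[Si](C)(C)C)O1
F5 | step 9 | 2-(methoxycarbonyl)-2-{[(4-methoxyphenyl)methoxy]methyl}-6,6-dimethylcyclohex-3-ene-1-carboxylic acid (acid cis to ester; C5 and C10 as in 15) | COC(=O)[C@@]1(COCc2ccc(OC)cc2)C=CCC(C)(C)[C@H]1C(=O)O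
F6 | step 19 | (1E,3E)-1,4-bis(trimethylsilyloxy)buta-1,3-diene | C[Si](C)(C)O/C=C/C=C/O[Si](C)(C)C
F7 | step 19 | C11, C14 bis(trimethylsilyl) analogue of 29 | CC(=O)[C@@]23C(=O)OC[C@]4([C@@H](OC(C)=O)CCC(C)(C)[C@H]4CO[Si](C)(C)C(C)(C)C)[C@@H]2[C@@H](O[Si](C)(C)C)C=C[C@H]3O[Si](C)(C)C
F8 | step 19 | 11,14-diol corresponding to 29 | CC(=O)[C@@]23C(=O)OC[C@]4([C@@H](OC(C)=O)CCC(C)(C)[C@H]4CO[Si](C)(C)C(C)(C)C)[C@@H]2[C@@H](O)C=C[C@H]3O
F9 | step 21 | bromohydrin from 31 (C15 alcohol, C15 epimers) | BrCC(O)[C@@]23C(=O)OC[C@]4([C@@H](OC(C)=O)CCC(C)(C)[C@H]4CO[Si](C)(C)C(C)(C)C)[C@@H]2[C@@H](O[Si](C)(C)C(C)(C)C)C=C[C@H]3O[Si](C)(C)C(C)(C)C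
F10 | step 21 | ring D alcohol (15-hydroxy analogue of 32, C15 epimers) | C1C(O)[C@@]23C(=O)OC[C@]4([C@@H](OC(C)=O)CCC(C)(C)[C@H]4CO[Si](C)(C)C(C)(C)C)[C@@H]2[C@@H](O[Si](C)(C)C(C)(C)C)C[C@@H]1[C@H]3O[Si](C)(C)C(C)(C)C
F11 | step 13 | tert-butyl carbonate of 18 (at the C20 oxygen) | CC(C)(C)OC(=O)OC[C@@]1(COCc2ccc(OC)cc2)C=CCC(C)(C)[C@H]1CO[Si](C)(C)C(C)(C)C
F12 | step 13 | iodo cyclic carbonate (C20–O–CO–O–C1; iodine at C2 trans to the C1 oxygen) | O=C1OC[C@@]2(COCc3ccc(OC)cc3)[C@@H](O1)[C@H](I)CC(C)(C)[C@H]2CO[Si](C)(C)C(C)(C)C
F13 | step 13 | cyclic carbonate of diol 20 | O=C1OC[C@@]2(COCc3ccc(OC)cc3)[C@@H](O1)CCC(C)(C)[C@H]2CO[Si](C)(C)C(C)(C)C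
A1 | alternative 1 | cis-fused methylenecyclobutane photoadduct (C8–C15 and C14–C16 bonds) | C=C1C[C@]2(C(=O)OC[C@]3([C@@H](OC(C)=O)CCC(C)(C)[C@H]3CO[Si](C)(C)C(C)(C)C)[C@@H]2[C@@H](O[Si](C)(C)C(C)(C)C)CC4=O)[C@]14O[Si](C)(C)C(C)(C)C
A2 | alternative 1 | lactone-fused 2-silyloxy enone (C13 ketone, C14 silyloxy, C8=C14) | O=C1C[C@H](O[Si](C)(C)C(C)(C)C)[C@@H]2C(=C1O[Si](C)(C)C(C)(C)C)C(=O)OC[C@]23[C@@H](OC(C)=O)CCC(C)(C)[C@H]3CO[Si](C)(C)C(C)(C)C
A3 | alternative 1 | allene (propa-1,2-diene) | C=C=C
A4 | alternative 2 | spiro α,β-unsaturated δ-lactone with ring A, C1 hydroxyl and quaternary C10 | O=C1C=C[C@]2(CO1)[C@@H](O)CCC(C)(C)[C@H]2CO[Si](C)(C)C(C)(C)C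
A5 | alternative 2 | 6-(tert-butyldimethylsilyloxy)-5-[6-(tert-butyldimethylsilyloxy)-2H-pyran-3-yl]-4,4-dimethylhexanal (C5 as in the target) | O=CCCC(C)(C)[C@@H](CO[Si](C)(C)C(C)(C)C)C1=CC=C(O[Si](C)(C)C(C)(C)C)OC1
A6 | alternative 3 | tetracyclic 11-ketone with the C15-oxo C16-methylene ring D | C=C1C(=O)[C@@]23C(=O)OC[C@]4([C@@H](OC(C)=O)CCC(C)(C)[C@H]4CO[Si](C)(C)C(C)(C)C)[C@@H]2C(=O)C[C@@H]1[C@H]3O[Si](C)(C)C(C)(C)C
A7 | alternative 3 | ring C enone (C11 ketone, C12=C13) with acryloyl group on C8 and C14 silyloxy | C=CC(=O)[C@@]23C(=O)OC[C@]4([C@@H](OC(C)=O)CCC(C)(C)[C@H]4CO[Si](C)(C)C(C)(C)C)[C@@H]2C(=O)C=C[C@H]3O[Si](C)(C)C(C)(C)C
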